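**Assumption:** the target is written, and delivered, as the chelated enol of its β-keto ester. The (S)-catalyst in step 4 is chosen from the formyl C–H···O binding model; if a trial run showed the opposite facial sense, its mirror image would be used with no other change.

**Plan**
1. Feature and key cut: the cis β-hydroxy ketone made of the ring-B ketone carbon, the adjacent ring B/ring C fusion CH and the C(OH)CH3 carbon of ring C is an opened 4,5-dihydroisoxazole. Cutting the ketone–CH bond (with the carbinol C–O bond) leads back to a nitrile oxide on ring A and a 1-methylcyclopentene, already tied together through the E-alkylidene γ-lactone (ring D).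
2. Further cuts: the exocyclic C=C of ring D (Horner–Wadsworth–Emmons) gives ring-A aldehyde 7 and phosphonolactone 15. Ring A is cut by Diels–Alder into silyloxy diene 4 and dienal 6. The lactone goes back by Claisen rearrangement to (R)-4-silyloxycyclopentenone 8.
3. Forward order: ring A (step 4), rings C and D (steps 5–8), union (step 9), ring B together with the dihydroisoxazole (step 11), then N–O cleavage and enol release (steps 12–13).
4. Stereochemistry: the three ring-A centres come from the catalyst-controlled endo Diels–Alder. The two lactone centres come from the chiral-pool enone by anti MeLi addition and suprafacial Claisen shift. The ring-fusion CH and the tertiary carbinol come from the tether-directed syn cycloaddition.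

Key step: step 11

**Route**

Step 1
Reactants: 1 methyl acetoacetate; 2 2,2-dimethoxyacetaldehyde
Product: 3 methyl (2Z)-2-acetyl-4,4-dimethoxybut-2-enoate
Conditions: piperidine (10 mol %), AcOH (10 mol %), CH2Cl2, 4 Å MS, 0 °C → rt
Reagents that add atoms: none
Why: Knoevenagel condensation of the active methylene of 1 with the non-enolisable aldehyde 2; the isomer with the acetal carbon cis to the ester (Z) is expected to predominate and is the one the cycloaddition needs, and the E isomer can be re-equilibrated with the amine catalyst.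

Step 2
Reactants: 3 methyl (2Z)-2-acetyl-4,4-dimethoxybut-2-enoate
Product: 4 methyl (2Z)-4,4-dimethoxy-2-{1-[(triisopropylsilyl)oxy]ethenyl}but-2-enoate
Conditions: TIPSOTf, Et3N, CH2Cl2, 0 °C
Reagents that add atoms: triisopropylsilyl trifluoromethanesulfonate, CC(C)[Si](OS(=O)(=O)C(F)(F)F)(C(C)C)C(C)C
Why: Soft enolisation of the methyl ketone (silyl triflate with amine base) gives the cross-conjugated 2-silyloxy diene, the standard preparation of silyloxy dienes from enones; no stereocentre forms and the alkene geometry is kept.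

Step 3
Reactants: 5 methacrolein
Product: 6 (2E)-4-methylpenta-2,4-dienal
Conditions: Ph3P=CHCHO, toluene, 80 °C, methacrolein in excess (3 equiv)
Reagents that add atoms: (triphenylphosphoranylidene)acetaldehyde, O=CC=P(c1ccccc1)(c1ccccc1)c1ccccc1
Why: Wittig olefination with the stabilised formylmethylene ylide gives the E enal, and the excess of methacrolein keeps the product from a second homologation.

Step 4
Reactants: 4 methyl (2Z)-4,4-dimethoxy-2-{1-[(triisopropylsilyl)oxy]ethenyl}but-2-enoate; 6 (2E)-4-methylpenta-2,4-dienal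
Product: 7 methyl (4R,5S,6S)-6-(dimethoxymethyl)-5-formyl-4-(prop-1-en-2-yl)-2-[(triisopropylsilyl)oxy]cyclohex-1-ene-1-carboxylate
Conditions: (S)-3,3-diphenyl-1-(o-tolyl)tetrahydro-1H,3H-pyrrolo[1,2-c][1,3,2]oxazaborole·HNTf2 (20 mol %), CH2Cl2, −78 → −40 °C
Reagents that add atoms: none
Why: Enantioselective Diels–Alder reaction under cationic oxazaborolidine activation of the enal: the silyloxy group directs para and the acetal-bearing terminus ortho so that the diene CH2 bonds to the enal β-carbon, the endo formyl group places the acetal-bearing carbon cis to the formyl-bearing carbon, the E dienal fixes isopropenyl trans to formyl, and the catalyst's face selection sets the absolute configuration of all three centres.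

Step 5
Reactants: 8 (4R)-4-[(tert-butyldimethylsilyl)oxy]cyclopent-2-en-1-one
Product: 9 (1S,4R)-4-[(tert-butyldimethylsilyl)oxy]-1-methylcyclopent-2-en-1-ol
Conditions: MeLi, Et2O, −78 °C; then H2O
Reagents that add atoms: methyllithium, [Li]C
Why: 1,2-Addition of methyllithium to the enone carbonyl from the face anti to the C4 silyloxy group puts the new tertiary OH cis to OTBS (methyl trans), as is usual for 4-silyloxycyclopentenones.

Step 6
Reactants: 9 (1S,4R)-4-[(tert-butyldimethylsilyl)oxy]-1-methylcyclopent-2-en-1-ol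
Product: 11 2-[(1S,5R)-5-[(tert-butyldimethylsilyl)oxy]-3-methylcyclopent-2-en-1-yl]-N,N-dimethylacetamide, via ketene N,O-acetal 10 (not isolated)
Conditions: MeC(OMe)2NMe2 (5 equiv), xylene, 140 °C
Reagents that add atoms: N,N-dimethylacetamide dimethyl acetal, COC(C)(OC)N(C)C
Why: Eschenmoser–Claisen rearrangement: the ketene N,O-acetal formed on the tertiary alcohol shifts suprafacially across the cyclopentene, so the new C–C bond forms at the allylic terminus next to C–OTBS on the face of the departing oxygen (cis to OTBS) and leaves the trisubstituted methyl alkene.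

Step 7
Reactants: 11 2-[(1S,5R)-5-[(tert-butyldimethylsilyl)oxy]-3-methylcyclopent-2-en-1-yl]-N,N-dimethylacetamide
Product: 13 (3aS,6aR)-5-methyl-3,3a,6,6a-tetrahydro-2H-cyclopenta[b]furan-2-one, via hydroxy amide 12 (not isolated)
Conditions: 1 M aq. HCl, THF, 45 °C
Reagents that add atoms: none
Why: Acid removes the TBS ether and the cis γ-hydroxy amide lactonises by N-to-O acyl transfer to the cis-fused γ-lactone (lactonisation), with no change at either stereocentre.

Step 8
Reactants: 13 (3aS,6aR)-5-methyl-3,3a,6,6a-tetrahydro-2H-cyclopenta[b]furan-2-one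
Product: 15 diethyl [(3aS,6aR)-5-methyl-2-oxo-3,3a,6,6a-tetrahydro-2H-cyclopenta[b]furan-3-yl]phosphonate (C3 epimers), via enol phosphate 14 (not isolated)
Conditions: LiN(iPr)2 (1.1 equiv), THF, −78 °C; ClP(O)(OEt)2; LiN(iPr)2 (1.2 equiv), −78 → 0 °C; then AcOH
Reagents that add atoms: diethyl chlorophosphate, CCOP(=O)(Cl)OCC
Why: Wiemer phosphonylation: the lactone enolate is O-phosphorylated and a second equivalent of base induces the 1,3 O-to-C phosphoryl shift to the stabilised α-phosphono enolate; the new α-centre is of no consequence because it becomes sp2 in step 9.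

Step 9
Reactants: 7 methyl (4R,5S,6S)-6-(dimethoxymethyl)-5-formyl-4-(prop-1-en-2-yl)-2-[(triisopropylsilyl)oxy]cyclohex-1-ene-1-carboxylate; 15 diethyl [(3aS,6aR)-5-methyl-2-oxo-3,3a,6,6a-tetrahydro-2H-cyclopenta[b]furan-3-yl]phosphonate
Product: 16 methyl (4R,5S,6S)-6-(dimethoxymethyl)-5-{(E)-[(3aR,6aR)-5-methyl-2-oxo-6,6a-dihydro-2H-cyclopenta[b]furan-3(3aH)-ylidene]methyl}-4-(prop-1-en-2-yl)-2-[(triisopropylsilyl)oxy]cyclohex-1-ene-1-carboxylate
Conditions: LiCl, DBU, MeCN, 0 °C → rt
Reagents that add atoms: none
Why: Horner–Wadsworth–Emmons olefination under Masamune–Roush conditions, mild enough to spare the α-stereocentre of 7, the silyl enol ether and the acetal; α-phosphono γ-lactones with α-branched aldehydes should favour the E alkylidene lactone (ring-A carbon trans to the lactone carbonyl), the geometry that points ring A at the cyclopentene.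

Step 10
Reactants: 16 HWE product (dimethyl acetal)
Product: 18 methyl (4R,5S,6S)-6-[(hydroxyimino)methyl]-5-{(E)-[(3aR,6aR)-5-methyl-2-oxo-6,6a-dihydro-2H-cyclopenta[b]furan-3(3aH)-ylidene]methyl}-4-(prop-1-en-2-yl)-2-[(triisopropylsilyl)oxy]cyclohex-1-ene-1-carboxylate, via aldehyde 17 (not isolated)
Conditions: NH2OH·HCl, NaOAc, AcOH/THF/H2O (3:1:1), 40 °C
Reagents that add atoms: hydroxylamine hydrochloride, [NH3+]O.[Cl-]
Why: Buffered acid unmasks the dimethyl acetal and hydroxylamine traps the aldehyde at once as the aldoxime (oximation), while the TIPS enol ether keeps the β-keto ester from condensing to an isoxazolone and the ring-A centres stay untouched.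

Step 11
Reactants: 18 aldoxime
Product: 21 TIPS-protected pentacyclic 4,5-dihydroisoxazole (rings A–D plus the dihydroisoxazole; see list), via hydroximoyl chloride 19 (not isolated), via nitrile oxide 20 (not isolated)
Conditions: NCS (1.05 equiv), pyridine (cat.), CHCl3, 0 °C → rt; then dilution into toluene (0.002 M), Et3N by syringe pump over 12 h, 60 °C
Reagents that add atoms: none
Why: Chlorination of the aldoxime and dehydrochlorination give nitrile oxide 20, which adds in a concerted, suprafacial [3+2] fashion to the trisubstituted cyclopentene double bond (intramolecular nitrile oxide–alkene cycloaddition, the closest known type being such cycloadditions that close six- and seven-membered carbocycles). Ring B closes in the fused (exo) mode, the dipole carbon bonding to the proximal alkene CH to form the seven-membered carbocycle, and the 4,5-dihydroisoxazole closes at the same time with oxygen on the distal methyl-bearing carbon. The new ring-fusion CH is controlled by the neighbouring lactone ring-fusion centre, because the tether through the E-alkylidene lactone can reach only the alkene face syn to the lactone α-carbon (cis 5/7 fusion), and the tertiary C–O centre follows from syn addition, which places oxygen cis to the new C–C bond exactly as in the cis β-hydroxy ketone of the target. Regioselectivity is enforced by the tether and matches the innate preference for oxygen at the more substituted alkene carbon. Chemoselectivity is secured by the substrate: the isopropenyl group is 1,3-trans to the dipole on ring A and cannot be bridged, the alkylidene lactone could only give a four-membered or bridgehead-imine ring, and high dilution with slow base addition suppresses furoxan formation and intermolecular capture.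

Step 12
Reactants: 21 pentacyclic 4,5-dihydroisoxazole
Product: 23 TIPS enol ether of the target (β-hydroxy ketone; see list), via hydroxy imine 22 (not isolated)
Conditions: Mo(CO)6 (1.2 equiv), MeCN/H2O (10:1), 80 °C
Reagents that add atoms: water, O
Why: Mo(CO)6-mediated reductive N–O cleavage gives the β-hydroxy imine, which the wet medium hydrolyses to the β-hydroxy ketone (the classical unmasking of a 4,5-dihydroisoxazole as an aldol); the method spares alkenes, esters and the silyl enol ether and touches no stereocentre.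

Step 13
Reactants: 23 TIPS enol ether of the target
Product: 24 target CNP0268969.1
Conditions: HF·pyridine, pyridine, THF, 0 °C → rt
Reagents that add atoms: none
Why: Fluoride cleaves the Si–O bond of the silyl enol ether (desilylation) under buffered, non-basic conditions, which avoids retro-aldol loss of the tertiary β-hydroxy ketone and releases the β-keto ester as its chelated enol.

**Compound list**

1 | methyl acetoacetate | COC(=O)CC(C)=O | starting material
2 | 2,2-dimethoxyacetaldehyde | COC(OC)C=O | starting material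
3 | methyl (2Z)-2-acetyl-4,4-dimethoxybut-2-enoate | CC(=O)/C(C(=O)OC)=C/C(OC)OC | intermediate
4 | methyl (2Z)-4,4-dimethoxy-2-{1-[(triisopropylsilyl)oxy]ethenyl}but-2-enoate | C=C(O[Si](C(C)C)(C(C)C)C(C)C)/C(C(=O)OC)=C/C(OC)OC | intermediate
5 | methacrolein | CC(=C)C=O | starting material
6 | (2E)-4-methylpenta-2,4-dienal | C=C(C)/C=C/C=O | intermediate
7 | methyl (4R,5S,6S)-6-(dimethoxymethyl)-5-formyl-4-(prop-1-en-2-yl)-2-[(triisopropylsilyl)oxy]cyclohex-1-ene-1-carboxylate (formyl cis to acetal, trans to isopropenyl) | C=C(C)[C@@H]1CC(O[Si](C(C)C)(C(C)C)C(C)C)=C(C(=O)OC)[C@@H](C(OC)OC)[C@H]1C=O | intermediate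
8 | (4R)-4-[(tert-butyldimethylsilyl)oxy]cyclopent-2-en-1-one | O=C1C=C[C@H](O[Si](C)(C)C(C)(C)C)C1 | starting material
9 | (1S,4R)-4-[(tert-butyldimethylsilyl)oxy]-1-methylcyclopent-2-en-1-ol (OH cis to OTBS) | C[C@@]1(O)C=C[C@H](O[Si](C)(C)C(C)(C)C)C1 | intermediate
10 | ketene N,O-acetal of 9 (1-(dimethylamino)ethenyl ether of the tertiary alcohol) | C=C(N(C)C)O[C@]1(C)C=C[C@H](O[Si](C)(C)C(C)(C)C)C1 | intermediate (not isolated)
11 | 2-[(1S,5R)-5-[(tert-butyldimethylsilyl)oxy]-3-methylcyclopent-2-en-1-yl]-N,N-dimethylacetamide (side chain cis to OTBS) | CN(C)C(=O)C[C@H]1C=C(C)C[C@H]1O[Si](C)(C)C(C)(C)C | intermediate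
12 | 2-[(1S,5R)-5-hydroxy-3-methylcyclopent-2-en-1-yl]-N,N-dimethylacetamide | CN(C)C(=O)C[C@H]1C=C(C)C[C@H]1O | intermediate (not isolated)
13 | (3aS,6aR)-5-methyl-3,3a,6,6a-tetrahydro-2H-cyclopenta[b]furan-2-one (cis-fused) | O=C1C[C@H]2C=C(C)C[C@H]2O1 | intermediate
14 | enol diethyl phosphate of lactone 13 (2-[(diethoxyphosphoryl)oxy]-5-methyl-6,6a-dihydro-3aH-cyclopenta[b]furan) | CCOP(=O)(OCC)OC1=C[C@H]2C=C(C)C[C@H]2O1 | intermediate (not isolated)
15 | diethyl [(3aS,6aR)-5-methyl-2-oxo-3,3a,6,6a-tetrahydro-2H-cyclopenta[b]furan-3-yl]phosphonate (C3 epimers) | CCOP(=O)(OCC)C1C(=O)O[C@@H]2CC(C)=C[C@H]12 | intermediate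
16 | methyl (4R,5S,6S)-6-(dimethoxymethyl)-5-{(E)-[(3aR,6aR)-5-methyl-2-oxo-6,6a-dihydro-2H-cyclopenta[b]furan-3(3aH)-ylidene]methyl}-4-(prop-1-en-2-yl)-2-[(triisopropylsilyl)oxy]cyclohex-1-ene-1-carboxylate | C=C(C)[C@@H]1CC(O[Si](C(C)C)(C(C)C)C(C)C)=C(C(=O)OC)[C@@H](C(OC)OC)[C@H]1/C=C2/C(=O)O[C@@H]3CC(C)=C[C@H]23 | intermediate
17 | 6-formyl analogue of 16 (acetal hydrolysed; all else as in 16) | C=C(C)[C@@H]1CC(O[Si](C(C)C)(C(C)C)C(C)C)=C(C(=O)OC)[C@@H](C=O)[C@H]1/C=C2/C(=O)O[C@@H]3CC(C)=C[C@H]23 | intermediate (not isolated)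
18 | 6-[(hydroxyimino)methyl] analogue of 16 (aldoxime; all else as in 16) | C=C(C)[C@@H]1CC(O[Si](C(C)C)(C(C)C)C(C)C)=C(C(=O)OC)[C@@H](C=NO)[C@H]1/C=C2/C(=O)O[C@@H]3CC(C)=C[C@H]23 | intermediate
19 | 6-[chloro(hydroxyimino)methyl] analogue of 16 (hydroximoyl chloride) | C=C(C)[C@@H]1CC(O[Si](C(C)C)(C(C)C)C(C)C)=C(C(=O)OC)[C@@H](C(Cl)=NO)[C@H]1/C=C2/C(=O)O[C@@H]3CC(C)=C[C@H]23 | intermediate (not isolated)
20 | nitrile oxide (ring-A C6 carbonitrile N-oxide; all else as in 16) | C=C(C)[C@@H]1CC(O[Si](C(C)C)(C(C)C)C(C)C)=C(C(=O)OC)[C@@H](C#[N+][O-])[C@H]1/C=C2/C(=O)O[C@@H]3CC(C)=C[C@H]23 | intermediate (not isolated)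
21 | pentacyclic 4,5-dihydroisoxazole: its C=N carbon joins ring-A C6 to the ring B/C fusion CH, its O-bearing carbon is the ring-C carbon carrying CH3; seven-membered ring B cis-fused to ring C, all four ring-B CH hydrogens syn; ring A as in 7 (TIPS enol ether, methyl ester, isopropenyl); ring D α-alkylidene γ-lactone | C=C(C)[C@@H]1CC(O[Si](C(C)C)(C(C)C)C(C)C)=C(C(=O)OC)[C@H]2C(=N5)[C@@H]3[C@@H]4C(=C[C@H]21)C(=O)O[C@@H]4C[C@]3(C)O5 | intermediate
22 | β-hydroxy imine from N–O cleavage of 21 (ring-B C=NH, ring-C tertiary OH) | C=C(C)[C@@H]1CC(O[Si](C(C)C)(C(C)C)C(C)C)=C(C(=O)OC)[C@H]2C(=N)[C@@H]3[C@@H]4C(=C[C@H]21)C(=O)O[C@@H]4C[C@]3(C)O | intermediate (not isolated)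
23 | TIPS enol ether of the target (ring-B ketone, cis tertiary OH on ring C) | C=C(C)[C@@H]1CC(O[Si](C(C)C)(C(C)C)C(C)C)=C(C(=O)OC)[C@H]2C(=O)[C@@H]3[C@@H]4C(=C[C@H]21)C(=O)O[C@@H]4C[C@]3(C)O | intermediate
24 | target CNP0268969.1: ring A cyclohexene enol methyl ester with isopropenyl, ring B cycloheptenone, ring C methylcyclopentanol, ring D α-alkylidene γ-lactone | C=C(C)[C@@H]1CC(O)=C(C(=O)OC)[C@H]2C(=O)[C@@H]3[C@@H]4C(=C[C@H]21)C(=O)O[C@@H]4C[C@]3(C)O | target

**Totals**
Total steps: 13. Longest linear sequence: 9 steps (steps 5–13, from enone 8). The ring-A branch is 8 steps (steps 1, 2, 4, 9–13) and step 3 is a one-step side branch.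

**Steps most likely to fail**

Step 4. What may go wrong: the push–pull diene may react by a stepwise Mukaiyama–Michael path that erodes endo and facial control, or the acetal may ionise at the boron Lewis acid. The fallback sets out from 6 and uses the parent diene of the catalyst's established scope, setting the acetal-bearing centre later by conjugate addition. Dienal 6 and 2-(triisopropylsilyloxy)buta-1,3-diene with the same oxazaborolidinium catalyst should give the silyl enol ether aldehyde F1. Horner–Wadsworth–Emmons reaction with 15 (LiCl, DBU, MeCN) should give the alkylidene lactone F2. Saegusa–Ito oxidation (Pd(OAc)2, O2, DMSO) should give the enone F3, and iodination (I2, pyridine) the α-iodoenone F4. Methoxycarbonylation (PdCl2(PPh3)2, CO, MeOH, Et3N) should give the 2-carbomethoxy enone F5. Conjugate addition of nitromethane (cat. DBU), axial and trans to isopropenyl and reversible, should give the nitro keto ester F6 as its enol. Silylation (TIPSCl, imidazole, DMF) should give the silyl enol ether F7. Mukaiyama dehydration of the primary nitro group (PhNCO, Et3N) should then give nitrile oxide 20, where the route is rejoined in step 11.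

Step 11. What may go wrong: dimerisation of the nitrile oxide to a furoxan, or intermolecular capture by an isopropenyl group, may outrun the slow seven-membered closure. The fallback sets out from oxime 18 and avoids a free nitrile oxide. Thermal intramolecular oxime–olefin cycloaddition through the NH-nitrone tautomer (toluene, 150 °C, sealed tube) should give the N-unsubstituted isoxazolidine F8, with the same tether-directed syn addition. N-Chlorination (NCS) should give the N-chloro isoxazolidine F9, and elimination of HCl (DBU) returns to dihydroisoxazole 21.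

Step 9. What may go wrong: base-induced epimerisation of the α-branched aldehyde, or poor E/Z control in the olefination. The fallback sets out from lactone 13 and aldehyde 7. The lithium enolate of 13 (LiN(iPr)2, THF, −78 °C) should add to 7 to give the β-hydroxy lactone F10 as a mixture at the two new centres. Mesylation (MsCl, Et3N) should give the mesylate F11, and E1cB elimination (DBU) should give the thermodynamically preferred E-alkylidene lactone 16.

**Further compounds**
F1 | step 4 | (1R,6R)-6-(prop-1-en-2-yl)-4-[(triisopropylsilyl)oxy]cyclohex-3-ene-1-carbaldehyde | C=C(C)[C@@H]1CC(O[Si](C(C)C)(C(C)C)C(C)C)=CC[C@H]1C=O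
F2 | step 4 | E-alkylidene lactone from F1 and 15 (ring-A silyl enol ether retained) | C=C(C)[C@@H]1CC(O[Si](C(C)C)(C(C)C)C(C)C)=CC[C@H]1/C=C2/C(=O)O[C@@H]3CC(C)=C[C@H]23
F3 | step 4 | trans-4-(alkylidene lactone methyl)-5-isopropenylcyclohex-2-enone | C=C(C)[C@@H]1CC(=O)C=C[C@H]1/C=C2/C(=O)O[C@@H]3CC(C)=C[C@H]23
F4 | step 4 | 2-iodo derivative of enone F3 | C=C(C)[C@@H]1CC(=O)C(I)=C[C@H]1/C=C2/C(=O)O[C@@H]3CC(C)=C[C@H]23
F5 | step 4 | 2-(methoxycarbonyl) derivative of enone F3 | C=C(C)[C@@H]1CC(=O)C(C(=O)OC)=C[C@H]1/C=C2/C(=O)O[C@@H]3CC(C)=C[C@H]23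
F6 | step 4 | nitromethyl β-keto ester (enol form; nitromethyl cis to the alkylidene-bearing carbon) | C=C(C)[C@@H]1CC(O)=C(C(=O)OC)[C@@H](C[N+](=O)[O-])[C@H]1/C=C2/C(=O)O[C@@H]3CC(C)=C[C@H]23
F7 | step 4 | TIPS enol ether of F6 | C=C(C)[C@@H]1CC(O[Si](C(C)C)(C(C)C)C(C)C)=C(C(=O)OC)[C@@H](C[N+](=O)[O-])[C@H]1/C=C2/C(=O)O[C@@H]3CC(C)=C[C@H]23
F8 | step 11 | N-unsubstituted isoxazolidine analogue of 21 (C–N carbon configuration not defined; it is removed in the next operation) | C=C(C)[C@@H]1CC(O[Si](C(C)C)(C(C)C)C(C)C)=C(C(=O)OC)[C@H]2C(N5)[C@@H]3[C@@H]4C(=C[C@H]21)C(=O)O[C@@H]4C[C@]3(C)O5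
F9 | step 11 | N-chloro isoxazolidine from F8 | C=C(C)[C@@H]1CC(O[Si](C(C)C)(C(C)C)C(C)C)=C(C(=O)OC)[C@H]2C(N5Cl)[C@@H]3[C@@H]4C(=C[C@H]21)C(=O)O[C@@H]4C[C@]3(C)O5
F10 | step 9 | β-hydroxy lactone (aldol adduct of 13 and 7; mixture at the carbinol and lactone α-carbons) | C=C(C)[C@@H]1CC(O[Si](C(C)C)(C(C)C)C(C)C)=C(C(=O)OC)[C@@H](C(OC)OC)[C@H]1C(O)C2C(=O)O[C@@H]3CC(C)=C[C@H]23
F11 | step 9 | methanesulfonate of F10 | C=C(C)[C@@H]1CC(O[Si](C(C)C)(C(C)C)C(C)C)=C(C(=O)OC)[C@@H](C(OC)OC)[C@H]1C(OS(C)(=O)=O)C2C(=O)O[C@@H]3CC(C)=C[C@H]23
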